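**Plan**

- Retrosynthetic cuts, in order: the oxindole N1–C2 amide bond (back to a nitroarene and an N-acyloxazolidinone); the pyrazinone N4=C5 bond (back to an azide and a methyl ester); the C–C bond between the stereocentre and the CH2 link (back to an arylacetyl imide and a dehydroalanine amide); the aryl–prenyl and aryl–CH2CO bonds.
- Forward: SNAr, decarboxylation and Suzuki–Miyaura prenylation give the arylacetic acid; a Michael addition joins the chain; the pyrazinone ring closes first and is aromatised; the oxindole ring closes last.
- Enabling feature: in the pyrazinone ring C5 carries the OMe group and is doubly bonded to N4, so N4=C5(OMe)–C6 is the methyl imidate of an α-amino acid methyl ester with C6 as α-carbon. The ester methoxy therefore stays in place if N4 arrives as an iminophosphorane and condenses with that ester carbonyl.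
- Stereochemistry: the only stereocentre (oxindole C3, S) is set in the Michael addition by (S)-4-benzyloxazolidin-2-one. The auxiliary stays on to the end, shielding the acidic C–H and serving as the acyl donor for the last lactamisation; the two other sp3 centres of the dihydropyrazinone are uncontrolled and vanish on aromatisation.

Key step: step 9

Remark: prenyl = 3-methylbut-2-en-1-yl. Racemic 2-bromopropanoic acid and methyl DL-serinate are used, because the centres they would define are erased in step 10. Azides 11, 13 and 15 are small azides to be handled in solution.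

Step 1
Reactants: 1 1-bromo-3-fluoro-2-nitrobenzene; 2 dimethyl malonate
Product: 3 dimethyl 2-(3-bromo-2-nitrophenyl)malonate
Conditions: K2CO3, DMF, 60 °C; then aq. HCl
Reagents that add atoms: none
Why: Nucleophilic aromatic substitution (SNAr), in which the malonate anion adds at the fluorine-bearing carbon ortho to the nitro group and fluoride, a far better leaving group than bromide in addition–elimination, is expelled, so the bromide is kept for step 3.

Step 2
Reactants: 3 dimethyl 2-(3-bromo-2-nitrophenyl)malonate
Product: 4 (3-bromo-2-nitrophenyl)acetic acid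
Conditions: 6 M HCl, AcOH, reflux
Reagents that add atoms: water, O
Why: Acid-catalysed hydrolysis of both esters followed by decarboxylation of the arylmalonic acid (malonic ester end game), to which the aryl bromide and the nitro group are inert.

Step 3
Reactants: 4 (3-bromo-2-nitrophenyl)acetic acid; 5 prenylboronic acid pinacol ester
Product: 6 (2-nitro-3-prenylphenyl)acetic acid
Conditions: PdCl2(IPent)(3-chloropyridine) [IPent = 1,3-bis(2,6-di(pentan-3-yl)phenyl)imidazol-2-ylidene] (2 mol%), KOH (aq.), THF, 65 °C; then aq. HCl
Reagents that add atoms: none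
Why: Suzuki–Miyaura coupling of an allylic boronate, in which oxidative addition into the nitro-activated C–Br bond is easy and the bulky N-heterocyclic carbene ligand is expected to direct reductive elimination to the unsubstituted allyl terminus, giving the linear prenyl arene and not the reverse-prenyl isomer, while the carboxylate is a spectator.

Step 4
Reactants: 6 (2-nitro-3-prenylphenyl)acetic acid; 7 (S)-4-benzyloxazolidin-2-one
Product: 9 (S)-4-benzyl-3-[(2-nitro-3-prenylphenyl)acetyl]oxazolidin-2-one, via mixed pivalic anhydride 8 (not isolated)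
Conditions: PivCl, Et3N, THF, −20 °C; then 7, LiCl, −20 °C to rt
Reagents that add atoms: none
Why: N-Acylation of the oxazolidinone through a mixed anhydride under the mild Et3N/LiCl protocol, chosen because it needs no strong base that would deprotonate the nitro-activated benzylic CH2, the hindered pivaloyl carbonyl directing attack to the arylacetyl carbonyl.

Step 5
Reactants: 10 2-bromopropanoic acid
Product: 11 2-azidopropanoic acid
Conditions: NaN3, DMSO, rt; then aq. HCl (0 °C), extraction into EtOAc, used as a solution
Reagents that add atoms: sodium azide, [N-]=[N+]=[N-].[Na+]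
Why: SN2 displacement of the α-bromide by azide in a dipolar aprotic solvent.

Step 6
Reactants: 11 2-azidopropanoic acid; 12 methyl DL-serinate hydrochloride
Product: 13 methyl N-(2-azidopropanoyl)serinate
Conditions: EDC·HCl, HOBt, N-methylmorpholine, CH2Cl2, 0 °C to rt
Reagents that add atoms: none
Why: Carbodiimide/HOBt amide coupling, in which the amine of the serine ester is acylated far faster than its hydroxyl group and the α-azido acid cannot form an oxazolone.

Step 7
Reactants: 13 methyl N-(2-azidopropanoyl)serinate
Product: 15 methyl 2-(2-azidopropanamido)prop-2-enoate, via serine O-mesylate 14 (not isolated)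
Conditions: MsCl, Et3N, CH2Cl2, 0 °C to rt
Reagents that add atoms: none
Why: O-Mesylation of the serine hydroxyl followed by base-induced β-elimination (E1cB) across the acidic α-C–H is the standard dehydroalanine synthesis; the product carries an azide and an electron-poor alkene and is to be stored cold and used promptly.

Step 8
Reactants: 9 (S)-4-benzyl-3-[(2-nitro-3-prenylphenyl)acetyl]oxazolidin-2-one; 15 methyl 2-(2-azidopropanamido)prop-2-enoate
Product: 17 methyl (4S)-2-(2-azidopropanamido)-5-[(S)-4-benzyl-2-oxooxazolidin-3-yl]-4-(2-nitro-3-prenylphenyl)-5-oxopentanoate, via chlorotitanium Z-enolate 16 (not isolated)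
Conditions: TiCl4, i-Pr2NEt, CH2Cl2, −78 to −40 °C; then 15, −40 to 0 °C; aq. NH4Cl
Reagents that add atoms: none
Why: Proposed new method: soft enolisation with TiCl4 and i-Pr2NEt should give the chelated Z-enolate 16, which is expected to add through the face opposite the benzyl group to the β-carbon of 15 (activated by titanium binding at its ester and amide carbonyls), setting the aryl-bearing centre as (S) while the α-amino centre arises by unselective protonation and does not matter; the closest known reaction type is the Evans chlorotitanium-enolate Michael addition of N-acyloxazolidinones to acrylates, acrylonitrile and vinyl ketones, here extended to a 2-acylaminoacrylate, a class known to accept carbon nucleophiles under Lewis-acid activation.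

Step 9
Reactants: 17 methyl (4S)-2-(2-azidopropanamido)-5-[(S)-4-benzyl-2-oxooxazolidin-3-yl]-4-(2-nitro-3-prenylphenyl)-5-oxopentanoate
Product: 19 (S)-4-benzyl-3-[(2S)-3-(3-methoxy-5-methyl-6-oxo-1,2,5,6-tetrahydropyrazin-2-yl)-2-(2-nitro-3-prenylphenyl)propanoyl]oxazolidin-2-one, via iminophosphorane 18 (not isolated)
Conditions: PPh3, toluene, 4 Å molecular sieves, rt, then 100 °C
Reagents that add atoms: none
Why: PPh3 adds to the terminal azide nitrogen and the phosphazide loses N2 to give iminophosphorane 18, whose nitrogen adds to the methyl ester carbonyl of the amino-acid unit; the oxazaphosphetane then collapses to Ph3P=O and the C5=N4 double bond, so the ester OMe is kept as the lactim ether (Staudinger–aza-Wittig sequence). The closest known reaction type is the intramolecular aza-Wittig reaction of azido esters to cyclic imidates. The six-membered ring closes by 6-exo-trig attack of N4 on the ester carbon, after the secondary amide has rotated to its cis form on heating. No stereocentre is created, and the aryl-bearing centre is untouched because the medium is neutral and its C–H lies in the imide, where it resists enolisation. The chemoselectivity needed (amino-ester carbonyl over the imide and carbamate carbonyls) is secured by ring size, six against eight or more, and the two pyrazinone oxygens are told apart because only the ester carbonyl is converted while the amide N1–C2=O stays as it is. Water must be excluded by the sieves so that 18 condenses instead of hydrolysing to the amine, which would close to the lactam.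

Step 10
Reactants: 19 (S)-4-benzyl-3-[(2S)-3-(3-methoxy-5-methyl-6-oxo-1,2,5,6-tetrahydropyrazin-2-yl)-2-(2-nitro-3-prenylphenyl)propanoyl]oxazolidin-2-one
Product: 20 (S)-4-benzyl-3-[(2S)-3-(3-methoxy-5-methyl-6-oxo-1,6-dihydropyrazin-2-yl)-2-(2-nitro-3-prenylphenyl)propanoyl]oxazolidin-2-one
Conditions: DDQ, toluene, rt
Reagents that add atoms: none
Why: Dehydrogenation by DDQ (hydride abstraction next to nitrogen, then proton loss) is driven by aromatisation to the pyrazinone and removes both uncontrolled centres, as in the oxidation of bis-lactim ethers and dihydropyrazines to pyrazines, while the prenyl CH2 on the nitro-deactivated ring is not expected to compete.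

Step 11
Reactants: 20 (S)-4-benzyl-3-[(2S)-3-(3-methoxy-5-methyl-6-oxo-1,6-dihydropyrazin-2-yl)-2-(2-nitro-3-prenylphenyl)propanoyl]oxazolidin-2-one
Product: 22 Astepyrazinol B, via aniline 21 (not isolated)
Conditions: Zn dust, AcOH, THF, 0 °C to rt, then 40 °C
Reagents that add atoms: none
Why: Dissolving-metal reduction of the nitro group gives aniline 21, which acylates itself on the N-acyloxazolidinone in a 5-exo-trig lactamisation and expels the auxiliary (reductive oxindole synthesis from a 2-nitrophenylacetic acid derivative); the mildly acidic, base-free medium should keep the C3–H centre set in step 8 from enolising, and the trisubstituted alkene and the methoxypyrazinone are inert to Zn/AcOH.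

**Compound list**

1 | 1-bromo-3-fluoro-2-nitrobenzene | O=[N+]([O-])c1c(F)cccc1Br | starting material
2 | dimethyl malonate | COC(=O)CC(=O)OC | starting material
3 | dimethyl 2-(3-bromo-2-nitrophenyl)malonate | COC(=O)C(C(=O)OC)c1cccc(Br)c1[N+](=O)[O-] | intermediate
4 | (3-bromo-2-nitrophenyl)acetic acid | OC(=O)Cc1cccc(Br)c1[N+](=O)[O-] | intermediate
5 | prenylboronic acid pinacol ester | CC(C)=CCB1OC(C)(C)C(C)(C)O1 | starting material
6 | (2-nitro-3-prenylphenyl)acetic acid | OC(=O)Cc1cccc(CC=C(C)C)c1[N+](=O)[O-] | intermediate
7 | (S)-4-benzyloxazolidin-2-one | O=C1OC[C@H](Cc2ccccc2)N1 | starting material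
8 | (2-nitro-3-prenylphenyl)acetic pivalic anhydride (formed in the flask) | CC(C)(C)C(=O)OC(=O)Cc1cccc(CC=C(C)C)c1[N+](=O)[O-] | intermediate
9 | (S)-4-benzyl-3-[(2-nitro-3-prenylphenyl)acetyl]oxazolidin-2-one | O=C(Cc1cccc(CC=C(C)C)c1[N+](=O)[O-])N1C(=O)OC[C@@H]1Cc1ccccc1 | intermediate
10 | 2-bromopropanoic acid (racemic) | CC(Br)C(=O)O | starting material
11 | 2-azidopropanoic acid (racemic) | CC(N=[N+]=[N-])C(=O)O | intermediate
12 | methyl DL-serinate hydrochloride | COC(=O)C(N)CO.Cl | starting material
13 | methyl N-(2-azidopropanoyl)serinate (mixture of stereoisomers) | COC(=O)C(CO)NC(=O)C(C)N=[N+]=[N-] | intermediate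
14 | methyl N-(2-azidopropanoyl)-O-(methylsulfonyl)serinate (formed in the flask) | COC(=O)C(COS(C)(=O)=O)NC(=O)C(C)N=[N+]=[N-] | intermediate
15 | methyl 2-(2-azidopropanamido)prop-2-enoate | C=C(NC(=O)C(C)N=[N+]=[N-])C(=O)OC | intermediate
16 | trichlorotitanium Z-enolate of 9 (formed in the flask) | Cl[Ti](Cl)(Cl)O/C(=C\c1cccc(CC=C(C)C)c1[N+](=O)[O-])N1C(=O)OC[C@@H]1Cc1ccccc1 | intermediate
17 | methyl (4S)-2-(2-azidopropanamido)-5-[(S)-4-benzyl-2-oxooxazolidin-3-yl]-4-(2-nitro-3-prenylphenyl)-5-oxopentanoate (mixture at C2 and at the azide-bearing carbon) | COC(=O)C(NC(=O)C(C)N=[N+]=[N-])C[C@@H](c1cccc(CC=C(C)C)c1[N+](=O)[O-])C(=O)N1C(=O)OC[C@@H]1Cc1ccccc1 | intermediate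
18 | iminophosphorane of 17 (N=PPh3 in place of N3; formed in the flask) | COC(=O)C(NC(=O)C(C)N=P(c1ccccc1)(c1ccccc1)c1ccccc1)C[C@@H](c1cccc(CC=C(C)C)c1[N+](=O)[O-])C(=O)N1C(=O)OC[C@@H]1Cc1ccccc1 | intermediate
19 | (S)-4-benzyl-3-[(2S)-3-(3-methoxy-5-methyl-6-oxo-1,2,5,6-tetrahydropyrazin-2-yl)-2-(2-nitro-3-prenylphenyl)propanoyl]oxazolidin-2-one (mixture at the two ring sp3 carbons) | COC1=NC(C)C(=O)NC1C[C@@H](c1cccc(CC=C(C)C)c1[N+](=O)[O-])C(=O)N1C(=O)OC[C@@H]1Cc1ccccc1 | intermediate
20 | (S)-4-benzyl-3-[(2S)-3-(3-methoxy-5-methyl-6-oxo-1,6-dihydropyrazin-2-yl)-2-(2-nitro-3-prenylphenyl)propanoyl]oxazolidin-2-one | COc1nc(C)c(=O)[nH]c1C[C@@H](c1cccc(CC=C(C)C)c1[N+](=O)[O-])C(=O)N1C(=O)OC[C@@H]1Cc1ccccc1 | intermediate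
21 | (S)-3-[(2S)-2-(2-amino-3-prenylphenyl)-3-(3-methoxy-5-methyl-6-oxo-1,6-dihydropyrazin-2-yl)propanoyl]-4-benzyloxazolidin-2-one (formed in the flask) | COc1nc(C)c(=O)[nH]c1C[C@@H](c1cccc(CC=C(C)C)c1N)C(=O)N1C(=O)OC[C@@H]1Cc1ccccc1 | intermediate
22 | Astepyrazinol B, (S)-3-[(3-methoxy-5-methyl-6-oxo-1,6-dihydropyrazin-2-yl)methyl]-7-(3-methylbut-2-en-1-yl)indolin-2-one | COc1nc(C)c(=O)[nH]c1C[C@@H]1C(=O)Nc2c(CC=C(C)C)cccc21 | target

**Step count**

Total: 11 steps. Longest linear sequence: 8 steps (1, 2, 3, 4, 8, 9, 10, 11); the acceptor 15 is made in a 3-step side branch (5, 6, 7).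

**Steps most likely to fail**

Step 8 (the proposed method). The enolate may be quenched by the amide N–H of 15, may add too slowly to the captodative alkene, or may lose facial control if the nitro or azide group competes for titanium. The fallback activates the acceptor instead of the donor and uses the auxiliary as a resolving handle. It sets out from 15: Boc2O and catalytic DMAP in MeCN should give methyl 2-[(2-azidopropanoyl)(tert-butoxycarbonyl)amino]prop-2-enoate F1, a doubly N-acylated dehydroalanine of the kind known to accept stabilised carbon acids under mild base. Imide 9, acidified by the nitroaryl and imide groups, is then added with catalytic Cs2CO3 or DBU in MeCN to give the adduct methyl (4S)-2-[(2-azidopropanoyl)(tert-butoxycarbonyl)amino]-5-[(S)-4-benzyl-2-oxooxazolidin-3-yl]-4-(2-nitro-3-prenylphenyl)-5-oxopentanoate F2. Facial control is not assured here, but the two epimers at the aryl carbon are diastereomers and should be separable by chromatography or crystallisation, the unwanted one being re-equilibrated with base. Mg(ClO4)2 in warm MeCN removes the Boc group from the imide nitrogen selectively, and the route is rejoined at 17.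

Step 9. The iminophosphorane may be hydrolysed before it condenses, or the ester carbonyl may react so slowly that the temperature needed starts deoxygenation of the nitro group by the phosphine; either way lactam instead of lactim ether would result. The fallback closes the ring as the lactam and methylates afterwards, with N1 blocked to fix the regiochemistry. It sets out from 17: Boc2O and DMAP in MeCN should give the N-Boc imide F2 already named above. PMe3 in wet THF reduces the azide, and the amine closes onto the ester to give the diketopiperazine tert-butyl 2-[(2S)-3-[(S)-4-benzyl-2-oxooxazolidin-3-yl]-2-(2-nitro-3-prenylphenyl)-3-oxopropyl]-5-methyl-3,6-dioxopiperazine-1-carboxylate F3. Me3OBF4 in CH2Cl2 then methylates the oxygen of the only remaining secondary lactam to give the lactim ether tert-butyl 2-[(2S)-3-[(S)-4-benzyl-2-oxooxazolidin-3-yl]-2-(2-nitro-3-prenylphenyl)-3-oxopropyl]-3-methoxy-5-methyl-6-oxo-5,6-dihydropyrazine-1(2H)-carboxylate F4. Mg(ClO4)2 in MeCN removes the Boc group, and the route is rejoined at 19.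

Step 11. Reduction may stall at the hydroxylamine, which would close to the N-hydroxy lactam; the hindered aniline may displace the auxiliary only slowly; and long exposure may allow the C3–H of the product to enolise. The fallback separates auxiliary removal, reduction and ring closure. It sets out from 20: LiOH and H2O2 in THF/water at 0 °C should cleave the auxiliary to (S)-3-(3-methoxy-5-methyl-6-oxo-1,6-dihydropyrazin-2-yl)-2-(2-nitro-3-prenylphenyl)propanoic acid F5. Fe powder and NH4Cl in aqueous EtOH reduce the nitro group to (S)-2-(2-amino-3-prenylphenyl)-3-(3-methoxy-5-methyl-6-oxo-1,6-dihydropyrazin-2-yl)propanoic acid F6. This amino acid should lactamise on standing in dilute AcOH, or with EDC·HCl in CH2Cl2 at 0 °C, and the route is rejoined at 22.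

Further compounds
F1 | step 8 | methyl 2-[(2-azidopropanoyl)(tert-butoxycarbonyl)amino]prop-2-enoate | C=C(N(C(=O)OC(C)(C)C)C(=O)C(C)N=[N+]=[N-])C(=O)OC
F2 | step 8 | methyl (4S)-2-[(2-azidopropanoyl)(tert-butoxycarbonyl)amino]-5-[(S)-4-benzyl-2-oxooxazolidin-3-yl]-4-(2-nitro-3-prenylphenyl)-5-oxopentanoate | COC(=O)C(N(C(=O)OC(C)(C)C)C(=O)C(C)N=[N+]=[N-])C[C@@H](c1cccc(CC=C(C)C)c1[N+](=O)[O-])C(=O)N1C(=O)OC[C@@H]1Cc1ccccc1
F3 | step 9 | tert-butyl 2-[(2S)-3-[(S)-4-benzyl-2-oxooxazolidin-3-yl]-2-(2-nitro-3-prenylphenyl)-3-oxopropyl]-5-methyl-3,6-dioxopiperazine-1-carboxylate | CC1NC(=O)C(C[C@@H](c2cccc(CC=C(C)C)c2[N+](=O)[O-])C(=O)N2C(=O)OC[C@@H]2Cc2ccccc2)N(C(=O)OC(C)(C)C)C1=O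
F4 | step 9 | tert-butyl 2-[(2S)-3-[(S)-4-benzyl-2-oxooxazolidin-3-yl]-2-(2-nitro-3-prenylphenyl)-3-oxopropyl]-3-methoxy-5-methyl-6-oxo-5,6-dihydropyrazine-1(2H)-carboxylate | COC1=NC(C)C(=O)N(C(=O)OC(C)(C)C)C1C[C@@H](c1cccc(CC=C(C)C)c1[N+](=O)[O-])C(=O)N1C(=O)OC[C@@H]1Cc1ccccc1
F5 | step 11 | (S)-3-(3-methoxy-5-methyl-6-oxo-1,6-dihydropyrazin-2-yl)-2-(2-nitro-3-prenylphenyl)propanoic acid | COc1nc(C)c(=O)[nH]c1C[C@@H](c1cccc(CC=C(C)C)c1[N+](=O)[O-])C(=O)O
F6 | step 11 | (S)-2-(2-amino-3-prenylphenyl)-3-(3-methoxy-5-methyl-6-oxo-1,6-dihydropyrazin-2-yl)propanoic acid | COc1nc(C)c(=O)[nH]c1C[C@@H](c1cccc(CC=C(C)C)c1N)C(=O)O
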